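Hold on to 1.62, the selectivity factor: the rate constant with which X attacks J over the one with which it attacks L, here above one.

L 1.0 M; X 1.10 M; Z 1.50 M; time 4.0 d

    L + X ⇌ E + J (K1 = 0.88, k1 = 2.79 × 10⁻⁵ /M/s)
    X + E ⇌ X.E, settled at all times (K2 = 2900 /M)
    E + Z ⇌ E.Z (K3 = 1000 /M, k3 = 0.00262 /M/s)
    X + J → X.J (k4 = 4.52 × 10⁻⁵ /M/s)

- part of the L that has reacted at 4.0 d
- share of the unused X that is free and not bound as X.E, at 4.0 d

You can read the time constants as a ladder. On the first rung X binds E at balance, and at the start X catches E ahead of Z, 3200 against 1500. Next comes L meeting X, with a time constant of 0.377 d, short against 4.0 d. Last comes the hand-over of bound E to Z, at first 9.39 d, a constant that shrinks in step with free X, so X.E is the early resting state of E and the X it holds comes back late.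

The end state needs no clock. Let l and j be L and J as fractions of the L charged. Free X is a factor in both attacks, so it cancels from their ratio, and if you leave out the falling back of E + J, then j = (l − l^s)/(s − 1). Each reacted L costs one X and each X.J one more, so the X spent per L charged is 2(1 − l) − j. Z can take up all the E, which makes X the limiting reagent. Setting the spending equal to 1.10 and making one pass from a trial l of 0.333 gives l = 0.324. Some X still sits in X.E at the asked time, so I put c close below 67.6%. In the end state, with E on Z and both bindings at balance, bound over free X is 2.90 times E.Z over Z, which gives a share of 29.6%; I have not reckoned how far the hand-over has come at the asked time, so I take this as a rough figure for fr.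

The forecast says 64% and 28%, picturing the late flask as one where “free X is quasi-steady”; the simulation gives 64.6% and 28.2%.

In this flask J was made 1.78 times as fast as it was used at 0.244 d but only 0.785 times as fast at 4.00 d, and l/(s j) from the final readings gives 0.812, while the rule turns the L of 35.4% into a J of 27.1% against the 26.9% that stood there. In the flask with 0.38 M of Z, the same rule turns its L of 44.2% into a J of 28.3%, and that flask held 27.5%.

The numbers of this flask stand for no real mixture; the rest is arithmetic.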